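Ring A (the acylfilicinic acid ring) is a cyclohexane-1,3,5-trione: its acetyl-bearing carbon and its CMe2 carbon are the two α-carbons of one ketone, and the two oxygenated carbons that flank the bridge-bearing carbon are a malonyl unit. The route rests on the two ring bonds that join these halves (acetyl-bearing C to C=O; CMe2 to C–OH). The key step makes both in one flask: the dianion of a keto-dioxinone, which masks the acetyl group so that its methyl cannot enolize, is C-acylated at the isopropyl carbon by methyl malonyl chloride, and the linear masked polyketide closes by Dieckmann condensation. Acid unmasking, then a Mannich-derived o-quinone methide from the chromene, complete the target.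

Key step: step 2

Assumption: the triones are drawn as the enol tautomers that match the target SMILES, tautomers are treated as one compound, and the target has no stereocentre.

Step 1
Reactants: 1 2,2,6-trimethyl-4H-1,3-dioxin-4-one; 2 2-methylpropanoyl chloride
Product: 3 keto-dioxinone 2,2-dimethyl-6-(3-methyl-2-oxobutyl)-4H-1,3-dioxin-4-one
Conditions: LiN(SiMe3)2 (2.1 equiv), THF, −78 °C; then 2, −78 → −20 °C; aq. HCl
Reagents that add atoms: none
Why: The lithium dienolate of 1 should react with the acid chloride at its exocyclic γ-carbon (vinylogous Claisen C-acylation of a dioxinone dienolate), the second equivalent of base holding the more acidic product 3 as its enolate so that it is not acylated again.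

Step 2
Reactants: 3 keto-dioxinone; 4 methyl 3-chloro-3-oxopropanoate (methyl malonyl chloride)
Product: 6 dioxinone-masked acetylfilicinic acid, via linear triketo ester 5 (not isolated)
Conditions: LiN(iPr)2 (2.2 equiv), THF, −78 → −30 °C; ZnCl2, −78 °C; then 4, −78 → 45 °C; aq. HCl
Reagents that add atoms: none
Why: LiN(iPr)2 first removes a proton from the CH2 between the ketone and the dioxinone and then the isopropyl C–H, the only other acidic site because the carbon that becomes the acetyl CH3 is held as the vinylic C-5 of the dioxinone; after exchange to zinc the tetrasubstituted enolate carbon attacks the acid chloride of 4 to give 5 (new bond CMe2–C-3 of 5), and on warming the dioxinone-stabilised carbanion at C-6 of 5 attacks the ester C-1 and expels methoxide (new bond between the carbon that will bear the acetyl group and the ring C=O). The closest known reactions are the terminal C-acylation of keto-dioxinone and β-keto ester dianions (Claisen condensation) and the Dieckmann cyclisation of 5-oxo esters to cyclohexane-1,3,5-triones, as used for syncarpic acid. Ring A closes by a 6-exo-trig acyl substitution through the enolate carbon (6-enolendo-exo-trig, allowed), helped by the gem-dimethyl group. No stereocentre is formed. The step needs attack through carbon and not oxygen in both acylations and closure to the carbocycle and not to the enol lactone: the covalent zinc enolate directs the first acylation to carbon, ZnCl2 also keeps the carbanion from being quenched by the acidic CH2 of 4, and the trione leaves the equilibrium as its vinylogous carboxylate because the expelled methoxide deprotonates it at once. No phloroglucinol can form, since the only other carbon that could close a six-membered ring is blocked in the dioxinone.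

Step 3
Reactants: 6 dioxinone-masked acetylfilicinic acid
Product: 8 acetylfilicinic acid, via β-keto acid 7 (not isolated)
Conditions: 2 M aq. HCl, 1,4-dioxane, 60 °C
Reagents that add atoms: none
Why: Acid hydrolysis of the dioxinone (a cyclic acylal of acetone) should give β-keto acid 7, which loses CO2 through the usual six-membered transition state to leave the methyl ketone (dioxinone unmasking, then β-keto acid decarboxylation), the temperature being kept below that of the retro-[4+2] fragmentation to the acyl ketene.

Step 4
Reactants: 9 1-(2,4,6-trihydroxyphenyl)ethan-1-one; 10 3-methylbut-2-enal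
Product: 11 chromene 1-(5,7-dihydroxy-2,2-dimethyl-2H-chromen-8-yl)ethan-1-one
Conditions: pyridine, 110 °C
Reagents that add atoms: none
Why: Knoevenagel-type condensation of the aldehyde at a free ring carbon and oxa-6π-electrocyclisation of the resulting dienone onto a neighbouring oxygen (pyridine-mediated chromenylation of a phloroglucinol) should give 11 by closure onto the OH ortho to the acetyl group, the 6-acetyl isomer from closure onto the para OH being removed by chromatography.

Step 5
Reactants: 11 chromene; 8 acetylfilicinic acid
Product: 13 target, via Mannich base 12 (not isolated)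
Conditions: Me2N=CH2 I (Eschenmoser's salt, 1.0 equiv), NaOAc, MeCN, 0 → 25 °C; then 8, 1,4-dioxane, 80 °C
Reagents that add atoms: N,N-dimethylmethyleneiminium iodide (Eschenmoser's salt), C[N+](C)=C.[I-]
Why: Mannich aminomethylation at C-6, the only free ring carbon of 11, gives 12, which on heating (protonation by the strongly acidic enol 8 assists) loses dimethylamine to an o-quinone methide that the only free ring carbon of 8 captures in a Michael addition (Mannich reaction, then o-quinone methide alkylation of a cyclic trione).

Compound list
1 | 2,2,6-trimethyl-4H-1,3-dioxin-4-one | CC1=CC(=O)OC(C)(C)O1 | starting material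
2 | 2-methylpropanoyl chloride | CC(C)C(Cl)=O | starting material
3 | 2,2-dimethyl-6-(3-methyl-2-oxobutyl)-4H-1,3-dioxin-4-one | CC(C)C(=O)CC1=CC(=O)OC(C)(C)O1 | intermediate
4 | methyl 3-chloro-3-oxopropanoate | COC(=O)CC(Cl)=O | starting material
5 | methyl 6-(2,2-dimethyl-4-oxo-4H-1,3-dioxin-6-yl)-4,4-dimethyl-3,5-dioxohexanoate | COC(=O)CC(=O)C(C)(C)C(=O)CC1=CC(=O)OC(C)(C)O1 | intermediate
6 | 6-(2,4-dihydroxy-3,3-dimethyl-6-oxocyclohexa-1,4-dien-1-yl)-2,2-dimethyl-4H-1,3-dioxin-4-one | CC1(C)OC(=O)C=C(O1)C1=C(O)C(C)(C)C(O)=CC1=O | intermediate
7 | 3-(2,4-dihydroxy-3,3-dimethyl-6-oxocyclohexa-1,4-dien-1-yl)-3-oxopropanoic acid | OC(=O)CC(=O)C1=C(O)C(C)(C)C(O)=CC1=O | intermediate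
8 | 2-acetyl-3,5-dihydroxy-4,4-dimethylcyclohexa-2,5-dien-1-one (acetylfilicinic acid) | CC(=O)C1=C(O)C(C)(C)C(O)=CC1=O | intermediate
9 | 1-(2,4,6-trihydroxyphenyl)ethan-1-one | CC(=O)c1c(O)cc(O)cc1O | starting material
10 | 3-methylbut-2-enal | CC(C)=CC=O | starting material
11 | 1-(5,7-dihydroxy-2,2-dimethyl-2H-chromen-8-yl)ethan-1-one | CC(=O)c1c(O)cc(O)c2C=CC(C)(C)Oc12 | intermediate
12 | 1-{6-[(dimethylamino)methyl]-5,7-dihydroxy-2,2-dimethyl-2H-chromen-8-yl}ethan-1-one | CC(=O)c1c(O)c(CN(C)C)c(O)c2C=CC(C)(C)Oc12 | intermediate
13 | 2-acetyl-6-[(8-acetyl-5,7-dihydroxy-2,2-dimethyl-2H-chromen-6-yl)methyl]-3,5-dihydroxy-4,4-dimethylcyclohexa-2,5-dien-1-one | CC(=O)C1=C(O)C(C)(C)C(O)=C(Cc2c(O)c3c(c(C(C)=O)c2O)OC(C)(C)C=C3)C1=O | target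

Total steps: 5. Longest linear sequence: 4 steps (steps 1, 2, 3 and 5); step 4 is the side branch.

Steps most likely to fail

Step 2. The tertiary carbanion may be quenched by proton transfer from the acidic CH2 of 4, the hindered enolate may be acylated on oxygen, or the second deprotonation at the methine may not go to completion. The same two ring bonds can then be made on the unmasked ketone with known chemistry. Setting out from 4, the Reformatsky reagent prepared from commercial 3-bromo-3-methylbutan-2-one F1 and Zn in THF (a regiospecific tertiary zinc enolate) is C-acylated by 4 to methyl 4,4-dimethyl-3,5-dioxohexanoate F2. KOtBu in THF then closes F2 by Dieckmann condensation to filicinic acid F3. C-acetylation of F3 (AcOH, dicyclohexylcarbodiimide, 4-dimethylaminopyridine, CH2Cl2; O-acylation, then acyl migration to carbon) gives 8, where the route is rejoined. Compounds 3 and 6 and step 3 are then not needed.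

Step 3. Hydrolysis may be slow, and the dioxinone may instead fragment to the acyl ketene, which the neighbouring enol oxygen captures before water does. That lactonisation is then made the intended path. Setting out from 6, thermolysis in toluene at 110 °C (retro-[4+2] with loss of acetone, then intramolecular ketene capture) should give 4,7-dihydroxy-8,8-dimethyl-2H-chromene-2,5(8H)-dione F4. This enol lactone of a strongly acidic trione is opened by aq. NaOH at 25 °C, and acidification releases CO2 from β-keto acid 7 to give 8.

Step 5. The o-quinone methide may be consumed by the chromene double bond or by a second phenol, and retro-Mannich exchange may scramble the halves into symmetrical dimers. The bridge carbon is then brought in at the aldehyde level. Setting out from 11, Vilsmeier–Haack formylation (POCl3, DMF) at the free C-6 gives 8-acetyl-5,7-dihydroxy-2,2-dimethyl-2H-chromene-6-carbaldehyde F5. Three-component reductive alkylation of 8 with F5 and Hantzsch ester (L-proline cat., CH2Cl2/EtOH; Knoevenagel condensation, then transfer hydrogenation of the alkylidene trione) gives 13 directly.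

Further compounds
F1 | step 2 | 3-bromo-3-methylbutan-2-one (purchased) | CC(=O)C(C)(C)Br
F2 | step 2 | methyl 4,4-dimethyl-3,5-dioxohexanoate | COC(=O)CC(=O)C(C)(C)C(C)=O
F3 | step 2 | 3,5-dihydroxy-4,4-dimethylcyclohexa-2,5-dien-1-one (filicinic acid) | CC1(C)C(O)=CC(=O)C=C1O
F4 | step 3 | 4,7-dihydroxy-8,8-dimethyl-2H-chromene-2,5(8H)-dione | O=C1C=C(O)C2=C(O1)C(C)(C)C(O)=CC2=O
F5 | step 5 | 8-acetyl-5,7-dihydroxy-2,2-dimethyl-2H-chromene-6-carbaldehyde | CC(=O)c1c(O)c(C=O)c(O)c2C=CC(C)(C)Oc12
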